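The west run, charged with 27 mM of reagent, has turned 30.9 % of its substrate into product by 40.0 h. The north run, with 60 mM, has turned 57.0 % by the same time. Your flask differs from them in its reagent and its time.

the same everywhere: left-handed substrate 10 mM; right-handed substrate 10 mM; free catalyst 0.25 mM; racemization catalyst 20 µM
- west: reagent 27 mM; run made earlier
- north: reagent 60 mM; run made earlier
- flask: reagent 40.0 mM; time 50 h

| run | time / h | left-handed product / % | right-handed product / % |
|---|---|---|---|
| west | 5.00 | 8.9 | 4.2 |
| west | 15.0 | 16.5 | 8.4 |
| west | 25.0 | 17.7 | 10.4 |
| west | 40.0 | 19.3 | 11.6 |
| north | 3.00 | 11.4 | 7.1 |
| north | 8.00 | 23.3 | 14.1 |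
| north | 15.0 | 28.4 | 18.5 |
| north | 40.0 | 35.8 | 21.2 |

(readings scatter by 0.5 percentage points)

- free catalyst is single-handed; left-handed substrate and right-handed substrate are mirror images of each other, charged as a racemate, each of them at the stated concentration
- an excess is the difference of the two amounts in percent of their sum
- an excess is below zero if the other one leads

1. left-handed product and right-handed product together, in percent of the left-handed substrate and right-handed substrate charged together, at 50 h
2. excess of left-handed product over right-handed product in the product at 50 h
3. whether the exchange between left-handed substrate and right-handed substrate keeps pace with the reaction: how far the product's excess at 50 h gets from its value without exchange to its value with instant exchange (above 80 % keeps pace, below 20 % hardly takes part, else lags behind)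

With 40.0 mM of reagent, more than west and less than north, the flask's yield has west's figure as a floor. North's is a roof, give or take the extra 10.0 h.

To tighten this, follow one substrate molecule picked blind of its hand. At every moment it either reacts or waits, so the negative logarithm of the share left sums its hazard, a pseudo-first-order rate, over the run. If that hazard scales with c(reagent), the sum divided by the charge of reagent is the same in both runs. West reads 0.0137 mM⁻¹ and north 0.0141 mM⁻¹, close given the scatter. Call their mean, 0.0139 mM⁻¹, the reach: hazard summed up to 40.0 h per unit of reagent charged.

On that scaling, west's reach with no later gain gives a floor of 42.2 %. For the roof, extend north's reach at the hazard of its last stretch, 0.00844 h⁻¹. That is generous, since north began at 0.0682 h⁻¹. The roof comes to 46.1 %, and the mean reach gives 42.7 %.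

The forecast, inside this bracket, says 43 % with excess 26 % and exchange that lags behind, holding that “Total conversion stalls, and the stall scales with reagent”.

The flask gives 42.9 %, excess 25.4 %, and exchange that lags behind, 54 % of the way.

    reagent + free catalyst + left-handed substrate → free catalyst + left-handed product (k = 9000 L² mol⁻² h⁻¹)
    reagent + free catalyst + right-handed substrate → free catalyst + right-handed product (k = 5000 L² mol⁻² h⁻¹)
    left-handed substrate + racemization catalyst ⇌ right-handed substrate + racemization catalyst, rate k3*[racemization catalyst]*[left-handed substrate] forward; the back reaction follows from the equilibrium constant (k = 3000 L mol⁻¹ h⁻¹)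
    reagent ⇌ dormant form (K = 0.390, k = 0.170 h⁻¹)
    free catalyst → spent catalyst (k = 0.0800 h⁻¹)

At 50.0 h free catalyst stands at 1.83 % of its charge and spent catalyst at 98.2 %. Read back over its 50 h, the flask's reach is 0.0140 mM⁻¹, beside your 0.0139 mM⁻¹ from the runs up to 40.0 h.

Now cut the reagent in the same flask to 10 mM. The reach gives 13.0 %, and the computed neighbour stands at 12.9 %.

Readings and results are simulated from invented constants; the scatter is artificial.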